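**Retrosynthetic overview**

- The strategy rests on the oxazole C4–Cl, which sits between N3 and the aryl-bearing C5. This is the chloride of a 4-hydroxyoxazole, whose keto tautomer is an oxazol-4(5H)-one.
- C4–Cl is traced back to C4=O (deoxychlorination, step 7). The oxazolone is the only ring built in the route; it is closed in step 6 from carboxamide 5 and α-bromoacyl chloride 9 by forming N3–C4 (acylation) and O1–C5 (alkylation).
- Amide 5 comes from 2-(trichloroacetyl)pyrrole by ring trichlorination, ammonolysis and N-SEM protection. Acid chloride 9 comes from 4-hydroxyphenylacetic acid by O-tosylation, acid chloride formation and α-bromination.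
- End game: SEM removal, then detosylation. The pyrrole and benzene rings are purchased.

Key step: step 6

Remark on the chemistry: compounds 9, 10 and 11 carry one benzylic stereocentre and are handled as racemates; this centre becomes the sp2 carbon C5 of the oxazole in step 7, and the target is achiral.

**Route**

Step 1
Reactants: 1 2-(trichloroacetyl)pyrrole
Product: 2 2,2,2-trichloro-1-(3,4,5-trichloro-1H-pyrrol-2-yl)ethanone
Conditions: SO2Cl2 (3.5 equiv), AcOH, rt → 60 °C
Reagents that add atoms: sulfuryl chloride, O=S(=O)(Cl)Cl
Why: Electrophilic aromatic chlorination of the pyrrole, which despite the acyl group should react at all three free ring carbons with excess reagent (C4 and C5 first, C3 last), while the trichloromethyl ketone is inert to the acidic medium.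

Step 2
Reactants: 2 2,2,2-trichloro-1-(3,4,5-trichloro-1H-pyrrol-2-yl)ethanone
Product: 3 3,4,5-trichloro-1H-pyrrole-2-carboxamide
Conditions: NH3 (gas, excess), MeCN, 0 °C → rt
Reagents that add atoms: ammonia, N
Why: Haloform-type acyl substitution, in which ammonia adds to the trichloromethyl ketone and the trichloromethyl anion leaves as chloroform, a standard way to turn 2-(trichloroacetyl)pyrroles into carboxamides.

Step 3
Reactants: 3 3,4,5-trichloro-1H-pyrrole-2-carboxamide; 4 2-(trimethylsilyl)ethoxymethyl chloride
Product: 5 3,4,5-trichloro-1-(2-trimethylsilylethoxymethyl)pyrrole-2-carboxamide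
Conditions: NaH (1.05 equiv), DMF, 0 °C; then SEMCl (1.05 equiv), 0 °C → rt
Reagents that add atoms: 2-(trimethylsilyl)ethoxymethyl chloride (compound 4), C[Si](C)(C)CCOCCl
Why: N-alkylation of a pyrrolide with an α-chloro ether, selective because one equivalent of base removes only the ring N–H, which three chlorines and the carbonyl make far more acidic than the carboxamide N–H.

Step 4
Reactants: 6 4-hydroxyphenylacetic acid
Product: 7 2-[4-(4-methylphenylsulfonyloxy)phenyl]acetic acid
Conditions: TsCl (1.1 equiv), 2 M aq NaOH (2.5 equiv), THF, 0 °C → rt; then 1 M HCl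
Reagents that add atoms: 4-methylbenzenesulfonyl chloride, Cc1ccc(S(=O)(=O)Cl)cc1
Why: Schotten–Baumann O-sulfonylation, in which the phenoxide is sulfonylated durably while any mixed carboxylic–sulfonic anhydride is hydrolysed back to the carboxylate.

Step 5
Reactants: 7 2-[4-(4-methylphenylsulfonyloxy)phenyl]acetic acid
Product: 9 racemic 2-bromo-2-[4-(4-methylphenylsulfonyloxy)phenyl]acetyl chloride, via arylacetyl chloride 8 (not isolated)
Conditions: SOCl2 (4 equiv), ClCH2CH2Cl, 65 °C; then NBS (1.2 equiv), 48% aq HBr (cat.), 80 °C; evaporate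
Reagents that add atoms: thionyl chloride, O=S(Cl)Cl; N-bromosuccinimide, O=C1CCC(=O)N1Br
Why: Thionyl chloride gives acid chloride 8, whose HBr-catalysed enolisation allows α-bromination by NBS at the benzylic carbon (the acid chloride variant of the Hell–Volhard–Zelinsky reaction), forming the new stereocentre as a racemate while the sulfonate-deactivated ring is not brominated.

Step 6
Reactants: 5 3,4,5-trichloro-1-(2-trimethylsilylethoxymethyl)pyrrole-2-carboxamide; 9 racemic 2-bromo-2-[4-(4-methylphenylsulfonyloxy)phenyl]acetyl chloride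
Product: 11 racemic 4-[4-oxo-2-[3,4,5-trichloro-1-(2-trimethylsilylethoxymethyl)pyrrol-2-yl]-5H-oxazol-5-yl]phenyl 4-methylbenzenesulfonate, via bromo imide 10 (not isolated)
Conditions: pyridine (1.2 equiv), CH2Cl2, 0 °C → rt; concentrate; NaF (3 equiv), DMF, rt, under Ar; used promptly in step 7
Reagents that add atoms: none
Why: The carboxamide nitrogen of 5 attacks the acyl chloride of 9 (pyridine takes up HCl, and an initial O-acyl isoimide would rearrange to the same imide) to give imide 10 and so form N3–C4, after which fluoride-assisted ionisation of the acidic imide N–H lets the pyrrole-side carbonyl oxygen displace the benzylic bromide and form O1–C5. This is the established preparation of 5H-oxazol-4-ones from primary amides and α-bromoacyl halides, applied here to a heteroaryl carboxamide. The single ring is closed in the 5-exo-tet mode by intramolecular O-alkylation. The new stereocentre C5 is formed as a racemate, no element controls it, and it is erased when C5 becomes sp2 in step 7. The step needs closure through oxygen to the five-membered ring and not through the pyrrole nitrogen to a six-membered pyrrolo[1,2-a]pyrazinedione, which the SEM group on the pyrrole nitrogen secures, while closure through the imide nitrogen would require a three-membered ring. Chemoselectivity between the two electrophilic carbons of 9 is not critical, because amide O-alkylation at the benzylic bromide followed by N-acylation would converge on the same oxazolone.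

Step 7
Reactants: 11 racemic 4-[4-oxo-2-[3,4,5-trichloro-1-(2-trimethylsilylethoxymethyl)pyrrol-2-yl]-5H-oxazol-5-yl]phenyl 4-methylbenzenesulfonate
Product: 12 4-[4-chloro-2-[3,4,5-trichloro-1-(2-trimethylsilylethoxymethyl)pyrrol-2-yl]oxazol-5-yl]phenyl 4-methylbenzenesulfonate
Conditions: POCl3 (5 equiv), BnEt3NCl (2 equiv), PhNEt2 (1.2 equiv), MeCN, 80 °C
Reagents that add atoms: phosphoryl chloride, O=P(Cl)(Cl)Cl; benzyltriethylammonium chloride (additional chloride source), CC[N+](CC)(CC)Cc1ccccc1.[Cl-]
Why: Proposed new method: the 5-aryl oxazol-4(5H)-one should enolise readily to the 4-hydroxyoxazole (its C5–H is benzylic and α to the carbonyl), POCl3 should phosphorylate the C4 oxygen, reversible C5-protonation by the anilinium salt should give a 5H-oxazolium ion in which C4 is an activated imidoyl-type carbon, chloride should add there with loss of dichlorophosphate, and loss of the C5 proton should restore the aromatic ring with the amine buffering HCl to spare the SEM group; the closest known reaction types are the POCl3 deoxychlorination of thiazol-4(5H)-ones and thiazolidine-2,4-dione to 4-chlorothiazoles and of oxazol-2(3H)-ones to 2-chlorooxazoles, and the O-triflation of oxazol-4(5H)-ones, which shows that the C4 oxygen is the reactive site.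

Step 8
Reactants: 12 4-[4-chloro-2-[3,4,5-trichloro-1-(2-trimethylsilylethoxymethyl)pyrrol-2-yl]oxazol-5-yl]phenyl 4-methylbenzenesulfonate
Product: 13 4-[4-chloro-2-(3,4,5-trichloro-1H-pyrrol-2-yl)oxazol-5-yl]phenyl 4-methylbenzenesulfonate
Conditions: Bu4NF (1 M in THF, 3 equiv), THF, 60 °C; aq NH4Cl
Reagents that add atoms: none
Why: Fluoride-induced SEM cleavage, in which attack at silicon triggers fragmentation to ethylene, formaldehyde and the well-stabilised trichloropyrrolide (protonated on work-up), while the tosylate still masks the phenol so that the liberated formaldehyde meets no electron-rich ring and any early loss of the tosylate would only anticipate step 9.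

Step 9
Reactants: 13 4-[4-chloro-2-(3,4,5-trichloro-1H-pyrrol-2-yl)oxazol-5-yl]phenyl 4-methylbenzenesulfonate
Product: 14 4-[4-chloro-2-(3,4,5-trichloro-1H-pyrrol-2-yl)oxazol-5-yl]phenol (target)
Conditions: 2 M aq NaOH (5 equiv), 1,4-dioxane, 70 °C; then 1 M HCl to pH 4
Reagents that add atoms: none
Why: Saponification of the aryl sulfonate by hydroxide attack at sulfur, run without an alcohol cosolvent so that no alkyl tosylate can re-alkylate the phenoxide, with the pyrrolide and phenoxide anions formed in the medium shielding the chlorooxazole from nucleophilic attack.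

**Compound list**

1 | 2-(trichloroacetyl)pyrrole | O=C(c1ccc[nH]1)C(Cl)(Cl)Cl | starting material
2 | 2,2,2-trichloro-1-(3,4,5-trichloro-1H-pyrrol-2-yl)ethanone | O=C(c1[nH]c(Cl)c(Cl)c1Cl)C(Cl)(Cl)Cl | intermediate
3 | 3,4,5-trichloro-1H-pyrrole-2-carboxamide | NC(=O)c1[nH]c(Cl)c(Cl)c1Cl | intermediate
4 | 2-(trimethylsilyl)ethoxymethyl chloride | C[Si](C)(C)CCOCCl | starting material
5 | 3,4,5-trichloro-1-(2-trimethylsilylethoxymethyl)pyrrole-2-carboxamide | C[Si](C)(C)CCOCn1c(C(N)=O)c(Cl)c(Cl)c1Cl | intermediate
6 | 4-hydroxyphenylacetic acid | OC(=O)Cc1ccc(O)cc1 | starting material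
7 | 2-[4-(4-methylphenylsulfonyloxy)phenyl]acetic acid | Cc1ccc(S(=O)(=O)Oc2ccc(CC(=O)O)cc2)cc1 | intermediate
8 | 2-[4-(4-methylphenylsulfonyloxy)phenyl]acetyl chloride (not isolated) | Cc1ccc(S(=O)(=O)Oc2ccc(CC(=O)Cl)cc2)cc1 | intermediate
9 | racemic 2-bromo-2-[4-(4-methylphenylsulfonyloxy)phenyl]acetyl chloride | Cc1ccc(S(=O)(=O)Oc2ccc(C(Br)C(=O)Cl)cc2)cc1 | intermediate
10 | racemic N-[2-bromo-2-[4-(4-methylphenylsulfonyloxy)phenyl]acetyl]-3,4,5-trichloro-1-(2-trimethylsilylethoxymethyl)pyrrole-2-carboxamide (not isolated) | Cc1ccc(S(=O)(=O)Oc2ccc(C(Br)C(=O)NC(=O)c3c(Cl)c(Cl)c(Cl)n3COCC[Si](C)(C)C)cc2)cc1 | intermediate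
11 | racemic 4-[4-oxo-2-[3,4,5-trichloro-1-(2-trimethylsilylethoxymethyl)pyrrol-2-yl]-5H-oxazol-5-yl]phenyl 4-methylbenzenesulfonate | O=C1N=C(c2c(Cl)c(Cl)c(Cl)n2COCC[Si](C)(C)C)OC1c1ccc(OS(=O)(=O)c2ccc(C)cc2)cc1 | intermediate
12 | 4-[4-chloro-2-[3,4,5-trichloro-1-(2-trimethylsilylethoxymethyl)pyrrol-2-yl]oxazol-5-yl]phenyl 4-methylbenzenesulfonate | Cc1ccc(S(=O)(=O)Oc2ccc(-c3oc(-c4c(Cl)c(Cl)c(Cl)n4COCC[Si](C)(C)C)nc3Cl)cc2)cc1 | intermediate
13 | 4-[4-chloro-2-(3,4,5-trichloro-1H-pyrrol-2-yl)oxazol-5-yl]phenyl 4-methylbenzenesulfonate | Cc1ccc(S(=O)(=O)Oc2ccc(-c3oc(-c4[nH]c(Cl)c(Cl)c4Cl)nc3Cl)cc2)cc1 | intermediate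
14 | 4-[4-chloro-2-(3,4,5-trichloro-1H-pyrrol-2-yl)oxazol-5-yl]phenol | Oc1ccc(-c2oc(-c3[nH]c(Cl)c(Cl)c3Cl)nc2Cl)cc1 | target

**Step count**

Total step count: 9. Longest linear sequence: 7 steps (steps 1, 2, 3, 6, 7, 8, 9).

**Steps most likely to fail**

1. Step 7 (proposed new method). The reaction may stop at the O-phosphorylated 4-hydroxyoxazole because chloride fails to displace phosphate at the electron-rich C4 position, or the acidic medium may strip the SEM group before chlorination is complete. The fallback uses known chemistry, sets out from 11 and returns at 12. Oxazolone 11 would be O-triflated (Tf2O, Et3N, CH2Cl2, −78 → 0 °C), a known reaction of oxazol-4(5H)-ones, to give 4-[2-[3,4,5-trichloro-1-(2-trimethylsilylethoxymethyl)pyrrol-2-yl]-4-(trifluoromethylsulfonyloxy)oxazol-5-yl]phenyl 4-methylbenzenesulfonate F1. The triflate would then be reduced with formate under palladium catalysis (Pd(OAc)2, PPh3, Et3N, HCO2H, DMF, 60 °C); the zerovalent palladium formed in the flask should insert into the C–OTf bond in preference to the pyrrole C–Cl bonds and the aryl tosylate, giving 4-[2-[3,4,5-trichloro-1-(2-trimethylsilylethoxymethyl)pyrrol-2-yl]oxazol-5-yl]phenyl 4-methylbenzenesulfonate F2. Electrophilic chlorination with NCS (1.1 equiv, MeCN, 60 °C) would then place chlorine at oxazole C4, the only free heteroaryl C–H, since the pyrrole is fully substituted and the benzene ring is deactivated by the sulfonate; this gives 12.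

2. Step 6. N-acylation of the hindered, electron-poor carboxamide may be too slow, so that base-induced dehydrochlorination of 9 to an aryl(bromo)ketene and its oligomerisation, or quaternisation of pyridine by the benzylic bromide, consumes the acid chloride. The enolisable product may also autoxidise at C5 if air is admitted. The fallback sets out from 5 and returns at 11. Amide 5 would be silylated (Me3SiCl, Et3N, toluene, rt; filtration of the ammonium salt) to 3,4,5-trichloro-N-trimethylsilyl-1-(2-trimethylsilylethoxymethyl)pyrrole-2-carboxamide F3. This would be acylated by 9 without any base (CH2Cl2 or toluene, rt → 50 °C), a known neutral imide synthesis driven by loss of Me3SiCl, giving imide 10. Imide 10 would be cyclised as before (NaF, DMF, rt) to 11.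

3. Step 1. Chlorination may stall at the 4,5-dichloro stage because two chlorines and the trichloroacetyl group deactivate C3, and forcing it may cause ipso-chlorination and loss of aromaticity. The fallback sets out from 1 and returns at 3. The order would be reversed: ammonolysis of 1 first (NH3, MeCN, rt) to the less deactivated 1H-pyrrole-2-carboxamide F4, then exhaustive electrophilic chlorination (NCS, 3.3 equiv, DMF, 50 °C; Na2SO3 work-up to reverse any N-chlorination) to give 3.

**Further compounds**

F1 | step 7 | 4-[2-[3,4,5-trichloro-1-(2-trimethylsilylethoxymethyl)pyrrol-2-yl]-4-(trifluoromethylsulfonyloxy)oxazol-5-yl]phenyl 4-methylbenzenesulfonate | Cc1ccc(S(=O)(=O)Oc2ccc(-c3oc(-c4c(Cl)c(Cl)c(Cl)n4COCC[Si](C)(C)C)nc3OS(=O)(=O)C(F)(F)F)cc2)cc1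
F2 | step 7 | 4-[2-[3,4,5-trichloro-1-(2-trimethylsilylethoxymethyl)pyrrol-2-yl]oxazol-5-yl]phenyl 4-methylbenzenesulfonate | Cc1ccc(S(=O)(=O)Oc2ccc(-c3oc(-c4c(Cl)c(Cl)c(Cl)n4COCC[Si](C)(C)C)nc3)cc2)cc1
F3 | step 6 | 3,4,5-trichloro-N-trimethylsilyl-1-(2-trimethylsilylethoxymethyl)pyrrole-2-carboxamide | C[Si](C)(C)CCOCn1c(C(=O)N[Si](C)(C)C)c(Cl)c(Cl)c1Cl
F4 | step 1 | 1H-pyrrole-2-carboxamide | NC(=O)c1ccc[nH]1
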